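The carbocycle of the target is an enolised 2-acylcyclohexane-1,3,5-trione (a dearomatised acylphloroglucinol), so each oxygen-bearing ring carbon is an acyl carbon flanked by α-carbons. The route exploits this by cutting two acyl–α bonds of that ring: the ring-fusion bond C4a–C8a shared with the dihydropyranone (chromene numbering) and the bond from the enol carbon C5 to C6, which carries the hexanoic acid arm. In one pot, a β-keto ester is C-acylated by an α-quaternary β-keto acid chloride and the ketone enolate then closes the six-membered ring by Dieckmann condensation. Both precursors are acyclic; the pyranone oxygen bridge is closed last.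

Key step: step 14

Remark 1: (DHQ)2AQN is assumed to open anhydride 8 in the sense that gives the (R)-half-ester 9; if the sense proves opposite, the pseudoenantiomer (DHQD)2AQN is used.
Remark 2: the enantiomer of the ammonium catalyst of step 8 is chosen to deliver the drawn configuration at the quaternary carbon.

Step 1
Reactants: 1 (4R)-limonene 1,2-oxide (cis/trans mixture)
Product: 3 (3R)-6-oxo-3-(prop-1-en-2-yl)heptanal, via limonene-1,2-diol 2 (not isolated)
Conditions: H5IO6, THF/H2O, 0 °C → rt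
Reagents that add atoms: water, O
Why: Acid-mediated epoxide hydrolysis followed by periodate glycol cleavage opens the ring at the former trisubstituted alkene, while the isopropenyl group and the ring stereocenter (the later chain stereocenter) are untouched.

Step 2
Reactants: 3 (3R)-6-oxo-3-(prop-1-en-2-yl)heptanal
Product: 4 (3R)-6-oxo-3-(prop-1-en-2-yl)heptanoic acid
Conditions: NaClO2, NaH2PO4, 2-methylbut-2-ene, t-BuOH/H2O, 0 °C → rt
Reagents that add atoms: sodium chlorite, [Na+].[O-]Cl=O
Why: Pinnick oxidation is selective for the aldehyde, the alkene scavenger protects the isopropenyl group from HOCl, and the stereocenter is not α to a carbonyl.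

Step 3
Reactants: 4 (3R)-6-oxo-3-(prop-1-en-2-yl)heptanoic acid
Product: 5 (3R)-6-methyl-3-(prop-1-en-2-yl)hept-6-enoic acid
Conditions: Ph3PCH3Br (2.5 equiv), KOt-Bu (2.5 equiv), THF, 0 °C → rt; then dilute HCl to pH 3
Reagents that add atoms: methyltriphenylphosphonium bromide, C[P+](c1ccccc1)(c1ccccc1)c1ccccc1.[Br-]
Why: Wittig methylenation of the methyl ketone should proceed on the inert carboxylate, and no stereocenter is α to the ketone.

Step 4
Reactants: 5 (3R)-6-methyl-3-(prop-1-en-2-yl)hept-6-enoic acid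
Product: 7 (3S)-3-(iodomethyl)-2,6-dimethylhepta-1,6-diene, via thiohydroxamate ester 6 (not isolated)
Conditions: 1-hydroxypyridine-2(1H)-thione, DCC, CH2Cl2, 0 °C → rt, dark; then CHI3 (excess), hν (tungsten lamp), rt
Reagents that add atoms: iodoform, IC(I)I
Why: Barton decarboxylative iodination removes the one surplus carbon; iodine-atom transfer from CHI3 to the primary radical should outrun cyclisation onto the distal 1,1-disubstituted alkene, and the stereocenter next to the radical carbon is retained (only its CIP label changes).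

Step 5
Reactants: 8 3-propylglutaric anhydride
Product: 9 (3R)-3-(2-methoxy-2-oxoethyl)hexanoic acid
Conditions: MeOH (10 equiv), (DHQ)2AQN (10 mol %), Et2O, −40 °C
Reagents that add atoms: methanol, CO
Why: Cinchona-alkaloid-catalysed methanolysis differentiates the enantiotopic carbonyl groups of the prochiral anhydride and so sets the propyl-bearing stereocenter.

Step 6
Reactants: 9 (3R)-3-(2-methoxy-2-oxoethyl)hexanoic acid; 10 potassium 3-(tert-butoxy)-3-oxopropanoate
Product: 12 1-tert-butyl 7-methyl (5R)-3-oxo-5-propylheptanedioate, via acyl imidazolide 11 (not isolated)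
Conditions: CDI, THF, rt; then 10 (2 equiv), MgCl2 (1 equiv), THF, rt → 45 °C; aq. citric acid
Reagents that add atoms: none
Why: The acyl imidazolide C-acylates the magnesium malonate half-ester and decarboxylation gives the β-keto ester (decarboxylative Claisen condensation) without touching the β-stereocenter.

Step 7
Reactants: 12 1-tert-butyl 7-methyl (5R)-3-oxo-5-propylheptanedioate; 7 (3S)-3-(iodomethyl)-2,6-dimethylhepta-1,6-diene
Product: 13 1-tert-butyl 7-methyl (5R)-2-[(2R)-5-methyl-2-(prop-1-en-2-yl)hex-5-en-1-yl]-3-oxo-5-propylheptanedioate (both C-2 epimers)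
Conditions: NaH, THF/DMF, 0 °C; then 7, 50 °C
Reagents that add atoms: none
Why: SN2 C-alkylation of the weakly basic β-keto ester enolate by the primary iodide should avoid E2; the iodide stereocenter is not involved and the new α-center is planarised again in step 8.

Step 8
Reactants: 13 mono-alkylated β-keto ester; 14 1-bromo-3-methylbut-2-ene
Product: 15 1-tert-butyl 7-methyl (2S,5R)-2-(3-methylbut-2-en-1-yl)-2-[(2R)-5-methyl-2-(prop-1-en-2-yl)hex-5-en-1-yl]-3-oxo-5-propylheptanedioate
Conditions: 14 (1.5 equiv), homochiral N-spiro bis(binaphthyl) ammonium bromide bearing 3,3′-bis(3,4,5-trifluorophenyl) groups (2 mol %, enantiomer that gives the (2S) product), CsOH·H2O, toluene, −40 °C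
Reagents that add atoms: none
Why: In this asymmetric phase-transfer alkylation the chiral ammonium–enolate ion pair shields one enolate face, so SN2 attack on prenyl bromide should set the quaternary center under catalyst control; the minor epimer is removed by chromatography.

Step 9
Reactants: 15 quaternary tert-butyl β-keto ester
Product: 17 (2S,5R)-7-methoxy-2-(3-methylbut-2-en-1-yl)-2-[(2R)-5-methyl-2-(prop-1-en-2-yl)hex-5-en-1-yl]-3,7-dioxo-5-propylheptanoic acid, via trimethylsilyl ester 16 (not isolated)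
Conditions: Me3SiOTf (2.5 equiv), 2,6-lutidine (3 equiv), CH2Cl2, 0 °C; then cold aq. citric acid; used at once below 0 °C
Reagents that add atoms: none
Why: Silyl-triflate-induced loss of isobutene under buffered, non-protic conditions cleaves only the tert-butyl ester and spares the methyl ester and the acid-sensitive prenyl and isopropenyl groups; any silyl enol ether is hydrolysed on work-up and the quaternary center cannot epimerise.

Step 10
Reactants: 17 β-keto acid
Product: 18 methyl (3R,6S)-7-chloro-6-(3-methylbut-2-en-1-yl)-6-[(2R)-5-methyl-2-(prop-1-en-2-yl)hex-5-en-1-yl]-5,7-dioxo-3-propylheptanoate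
Conditions: 1-chloro-N,N,2-trimethylprop-1-en-1-amine (1.2 equiv), CH2Cl2, 0 °C; evaporate, use crude
Reagents that add atoms: 1-chloro-N,N,2-trimethylprop-1-en-1-amine, CC(C)=C(Cl)N(C)C
Why: The α-chloroenamine makes the acid chloride under neutral conditions without free HCl, which outpaces decarboxylation of the β-keto acid and protects the alkenes; the quaternary α-carbon excludes ketene formation.

Step 11
Reactants: 19 (4S)-4-benzyl-3-propanoyl-1,3-thiazolidine-2-thione; 20 acetaldehyde
Product: 21 (4S)-4-benzyl-3-[(2S,3R)-3-hydroxy-2-methylbutanoyl]-1,3-thiazolidine-2-thione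
Conditions: TiCl4 (1.05 equiv), i-Pr2NEt (1.1 equiv), N-methyl-2-pyrrolidinone (1 equiv), CH2Cl2, 0 °C; then 20, −78 → 0 °C
Reagents that add atoms: none
Why: The syn-selective titanium-enolate aldol of the N-acylthiazolidinethione proceeds through a closed chair transition state of the (Z)-enolate with the auxiliary shielding one face, which sets both methyl-bearing centers of the later pyranone as (2S,3R), i.e. cis in the ring.

Step 12
Reactants: 21 syn-aldol adduct
Product: 22 (4S)-4-benzyl-3-{(2S,3R)-3-[(tert-butyldimethylsilyl)oxy]-2-methylbutanoyl}-1,3-thiazolidine-2-thione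
Conditions: t-BuMe2SiOTf, 2,6-lutidine, CH2Cl2, 0 °C
Reagents that add atoms: tert-butyldimethylsilyl trifluoromethanesulfonate, CC(C)(C)[Si](C)(C)OS(=O)(=O)C(F)(F)F
Why: Silylation of the secondary alcohol blocks O-acylation and retro-aldol cleavage in the following steps.

Step 13
Reactants: 22 silylated aldol adduct; 23 potassium 3-methoxy-3-oxopropanoate
Product: 24 methyl (4S,5R)-5-[(tert-butyldimethylsilyl)oxy]-4-methyl-3-oxohexanoate
Conditions: 23 (2 equiv), MgCl2, imidazole, THF, rt
Reagents that add atoms: none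
Why: The thiazolidinethione is an activated amide that acylates the magnesium malonate half-ester (decarboxylative Claisen condensation) under nearly neutral conditions, so the α-stereocenter should not epimerise.

Step 14
Reactants: 18 α-quaternary β-keto acid chloride; 24 methyl (4S,5R)-5-[(tert-butyldimethylsilyl)oxy]-4-methyl-3-oxohexanoate
Product: 26 methyl (3S)-3-[(5R)-3-{(2S,3R)-3-[(tert-butyldimethylsilyl)oxy]-2-methylbutanoyl}-2,4-dihydroxy-5-(3-methylbut-2-en-1-yl)-5-[(2R)-5-methyl-2-(prop-1-en-2-yl)hex-5-en-1-yl]-6-oxocyclohexa-1,3-dien-1-yl]hexanoate (one enol tautomer drawn), via triacylmethane 25 (not isolated)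
Conditions: 24, MgCl2 (1.2 equiv), pyridine (2.2 equiv), CH2Cl2, 0 °C; add 18, 0 °C → rt; then THF, LiN(SiMe3)2 (4.5 equiv), −78 → 0 °C; aq. NaH2PO4
Reagents that add atoms: none
Why: MgCl2 and pyridine generate the chelated magnesium enolate of 24, which attacks the acid chloride at carbon (magnesium-mediated C-acylation of a β-keto ester) and forms the first bond, giving triacylmethane 25 as its chelate. LiN(SiMe3)2 then deprotonates the only enolisable position of the remaining free ketone (the CH2 next to the propyl-bearing carbon, the other α-carbon being quaternary), and this enolate attacks the methyl ester carbonyl and expels methoxide, a Dieckmann condensation that closes the carbocycle in the 6-(enolendo)-exo-trig mode and forms the second bond. The closest known reaction types are this C-acylation and the Claisen cyclisation of polyketo ester anions to acylphloroglucinols. No stereocenter is created: the quaternary center has no α-hydrogen, and the acyl α-stereocenter lies next to a carbonyl that belongs to the delocalised triacylmethanide and is not enolised further. The step needs C- over O-acylation, which magnesium chelation secures, and Claisen over aldol closure onto the side-arm ketone, which is secured because the aldol is reversible while loss of methoxide and deprotonation of the trione are not.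

Step 15
Reactants: 26 silylated trione methyl ester
Product: 27 (3S)-3-[(5R)-3-{(2S,3R)-3-[(tert-butyldimethylsilyl)oxy]-2-methylbutanoyl}-2,4-dihydroxy-5-(3-methylbut-2-en-1-yl)-5-[(2R)-5-methyl-2-(prop-1-en-2-yl)hex-5-en-1-yl]-6-oxocyclohexa-1,3-dien-1-yl]hexanoic acid
Conditions: LiOH·H2O (4 equiv), THF/H2O, 0 °C → rt; then 1 M HCl to pH 3 at 0 °C
Reagents that add atoms: lithium hydroxide, [Li+].[OH-]
Why: Saponification of the unhindered methyl ester is done before the base-sensitive cis-pyranone exists; the trione is present as its delocalised enolate, which protects the acyl α-stereocenter and the β-silyloxy ketone from enolisation and elimination.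

Step 16
Reactants: 27 silylated trione acid
Product: 29 (3S)-3-[(2R,3S,8R)-5-hydroxy-2,3-dimethyl-8-(3-methylbut-2-en-1-yl)-8-[(2R)-5-methyl-2-(prop-1-en-2-yl)hex-5-en-1-yl]-4,7-dioxo-3,4,7,8-tetrahydro-2H-chromen-6-yl]hexanoic acid (CNP0294320.1), via hydroxy trione acid 28 (not isolated)
Conditions: 48% aq. HF, MeCN, 0 °C → rt; then PPTS (cat.), 4 Å molecular sieves, CH2Cl2, rt
Reagents that add atoms: none
Why: Desilylation frees the δ-hydroxyl, which condenses with the vinylogous acid (intramolecular vinylogous esterification, 6-exo-trig) at the ring carbonyl next to the quaternary carbon, because that carbon is the free ketone of the dominant enol tautomer and only this closure keeps the chelated enol O–H···O=C hydrogen bond under the mild, equilibrating conditions; the cis-dimethyl relationship comes unchanged from step 11.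

Compound list
1 | (4R)-limonene 1,2-oxide, (4R)-1-methyl-4-(prop-1-en-2-yl)-7-oxabicyclo[4.1.0]heptane, cis/trans mixture | CC(=C)[C@@H]1CCC2(C)OC2C1 | starting material
2 | (4R)-1-methyl-4-(prop-1-en-2-yl)cyclohexane-1,2-diol | CC(=C)[C@@H]1CCC(C)(O)C(O)C1 | intermediate
3 | (3R)-6-oxo-3-(prop-1-en-2-yl)heptanal | CC(=O)CC[C@H](CC=O)C(=C)C | intermediate
4 | (3R)-6-oxo-3-(prop-1-en-2-yl)heptanoic acid | CC(=O)CC[C@H](CC(=O)O)C(=C)C | intermediate
5 | (3R)-6-methyl-3-(prop-1-en-2-yl)hept-6-enoic acid | C=C(C)CC[C@H](CC(=O)O)C(=C)C | intermediate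
6 | 2-thioxopyridin-1(2H)-yl (3R)-6-methyl-3-(prop-1-en-2-yl)hept-6-enoate | C=C(C)CC[C@H](CC(=O)ON1C=CC=CC1=S)C(=C)C | intermediate
7 | (3S)-3-(iodomethyl)-2,6-dimethylhepta-1,6-diene | C=C(C)CC[C@H](CI)C(=C)C | intermediate
8 | 3-propylglutaric anhydride (4-propyloxane-2,6-dione) | CCCC1CC(=O)OC(=O)C1 | starting material
9 | (3R)-3-(2-methoxy-2-oxoethyl)hexanoic acid | OC(=O)C[C@@H](CCC)CC(=O)OC | intermediate
10 | potassium 3-(tert-butoxy)-3-oxopropanoate | CC(C)(C)OC(=O)CC(=O)[O-].[K+] | starting material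
11 | methyl (3R)-3-[2-(1H-imidazol-1-yl)-2-oxoethyl]hexanoate | O=C(C[C@@H](CCC)CC(=O)OC)n1ccnc1 | intermediate
12 | 1-tert-butyl 7-methyl (5R)-3-oxo-5-propylheptanedioate | CC(C)(C)OC(=O)CC(=O)C[C@@H](CCC)CC(=O)OC | intermediate
13 | 1-tert-butyl 7-methyl (5R)-2-[(2R)-5-methyl-2-(prop-1-en-2-yl)hex-5-en-1-yl]-3-oxo-5-propylheptanedioate (both C-2 epimers) | CC(C)(C)OC(=O)C(C[C@@H](CCC(C)=C)C(C)=C)C(=O)C[C@@H](CCC)CC(=O)OC | intermediate
14 | 1-bromo-3-methylbut-2-ene (prenyl bromide) | CC(C)=CCBr | starting material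
15 | 1-tert-butyl 7-methyl (2S,5R)-2-(3-methylbut-2-en-1-yl)-2-[(2R)-5-methyl-2-(prop-1-en-2-yl)hex-5-en-1-yl]-3-oxo-5-propylheptanedioate | CC(C)(C)OC(=O)[C@@](CC=C(C)C)(C[C@@H](CCC(C)=C)C(C)=C)C(=O)C[C@@H](CCC)CC(=O)OC | intermediate
16 | trimethylsilyl ester of acid 17 | C[Si](C)(C)OC(=O)[C@@](CC=C(C)C)(C[C@@H](CCC(C)=C)C(C)=C)C(=O)C[C@@H](CCC)CC(=O)OC | intermediate
17 | (2S,5R)-7-methoxy-2-(3-methylbut-2-en-1-yl)-2-[(2R)-5-methyl-2-(prop-1-en-2-yl)hex-5-en-1-yl]-3,7-dioxo-5-propylheptanoic acid | OC(=O)[C@@](CC=C(C)C)(C[C@@H](CCC(C)=C)C(C)=C)C(=O)C[C@@H](CCC)CC(=O)OC | intermediate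
18 | methyl (3R,6S)-7-chloro-6-(3-methylbut-2-en-1-yl)-6-[(2R)-5-methyl-2-(prop-1-en-2-yl)hex-5-en-1-yl]-5,7-dioxo-3-propylheptanoate | ClC(=O)[C@@](CC=C(C)C)(C[C@@H](CCC(C)=C)C(C)=C)C(=O)C[C@@H](CCC)CC(=O)OC | intermediate
19 | (4S)-4-benzyl-3-propanoyl-1,3-thiazolidine-2-thione | CCC(=O)N1C(=S)SC[C@@H]1Cc1ccccc1 | starting material
20 | acetaldehyde | CC=O | starting material
21 | (4S)-4-benzyl-3-[(2S,3R)-3-hydroxy-2-methylbutanoyl]-1,3-thiazolidine-2-thione | C[C@@H](O)[C@H](C)C(=O)N1C(=S)SC[C@@H]1Cc1ccccc1 | intermediate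
22 | (4S)-4-benzyl-3-{(2S,3R)-3-[(tert-butyldimethylsilyl)oxy]-2-methylbutanoyl}-1,3-thiazolidine-2-thione | C[C@@H](O[Si](C)(C)C(C)(C)C)[C@H](C)C(=O)N1C(=S)SC[C@@H]1Cc1ccccc1 | intermediate
23 | potassium 3-methoxy-3-oxopropanoate | COC(=O)CC(=O)[O-].[K+] | starting material
24 | methyl (4S,5R)-5-[(tert-butyldimethylsilyl)oxy]-4-methyl-3-oxohexanoate | C[C@@H](O[Si](C)(C)C(C)(C)C)[C@H](C)C(=O)CC(=O)OC | intermediate
25 | 1,9-dimethyl (4S,7R)-2-{(2S,3R)-3-[(tert-butyldimethylsilyl)oxy]-2-methylbutanoyl}-4-(3-methylbut-2-en-1-yl)-4-[(2R)-5-methyl-2-(prop-1-en-2-yl)hex-5-en-1-yl]-3,5-dioxo-7-propylnonanedioate (C-2 enolisable) | COC(=O)C(C(=O)[C@@H](C)[C@@H](C)O[Si](C)(C)C(C)(C)C)C(=O)[C@@](CC=C(C)C)(C[C@@H](CCC(C)=C)C(C)=C)C(=O)C[C@@H](CCC)CC(=O)OC | intermediate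
26 | methyl (3S)-3-[(5R)-3-{(2S,3R)-3-[(tert-butyldimethylsilyl)oxy]-2-methylbutanoyl}-2,4-dihydroxy-5-(3-methylbut-2-en-1-yl)-5-[(2R)-5-methyl-2-(prop-1-en-2-yl)hex-5-en-1-yl]-6-oxocyclohexa-1,3-dien-1-yl]hexanoate | C=C(C)CC[C@H](C[C@@]1(CC=C(C)C)C(=O)C([C@@H](CCC)CC(=O)OC)=C(O)C(C(=O)[C@@H](C)[C@@H](C)O[Si](C)(C)C(C)(C)C)=C1O)C(=C)C | intermediate
27 | the carboxylic acid of 26, (3S)-3-[(5R)-3-{(2S,3R)-3-[(tert-butyldimethylsilyl)oxy]-2-methylbutanoyl}-2,4-dihydroxy-5-(3-methylbut-2-en-1-yl)-5-[(2R)-5-methyl-2-(prop-1-en-2-yl)hex-5-en-1-yl]-6-oxocyclohexa-1,3-dien-1-yl]hexanoic acid | C=C(C)CC[C@H](C[C@@]1(CC=C(C)C)C(=O)C([C@@H](CCC)CC(=O)O)=C(O)C(C(=O)[C@@H](C)[C@@H](C)O[Si](C)(C)C(C)(C)C)=C1O)C(=C)C | intermediate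
28 | desilylated 27, (3S)-3-[(5R)-2,4-dihydroxy-3-[(2S,3R)-3-hydroxy-2-methylbutanoyl]-5-(3-methylbut-2-en-1-yl)-5-[(2R)-5-methyl-2-(prop-1-en-2-yl)hex-5-en-1-yl]-6-oxocyclohexa-1,3-dien-1-yl]hexanoic acid | C=C(C)CC[C@H](C[C@@]1(CC=C(C)C)C(=O)C([C@@H](CCC)CC(=O)O)=C(O)C(C(=O)[C@@H](C)[C@@H](C)O)=C1O)C(=C)C | intermediate
29 | (3S)-3-[(2R,3S,8R)-5-hydroxy-2,3-dimethyl-8-(3-methylbut-2-en-1-yl)-8-[(2R)-5-methyl-2-(prop-1-en-2-yl)hex-5-en-1-yl]-4,7-dioxo-3,4,7,8-tetrahydro-2H-chromen-6-yl]hexanoic acid (CNP0294320.1) | C=C(C)CC[C@H](C[C@@]1(CC=C(C)C)C(=O)C([C@@H](CCC)CC(=O)O)=C(O)C2=C1O[C@H](C)[C@H](C)C2=O)C(=C)C | target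

Total step count: 16
Longest linear sequence: 11 steps (steps 1–4, 7–10, 14–16)

Steps most likely to fail

Step 14. The hindered acid chloride may acylate slowly or on oxygen, the triacylmethane may lose an acyl group by retro-Claisen cleavage once strong base is added, or the ketone enolate may close by aldol addition onto the side-arm ketone. The fallback builds the ring first and attaches the acyl arm afterwards. It sets out from 18, which is added to the lithium enolate of methyl acetate (2 equiv, THF, −78 °C) to give 1,9-dimethyl (4S,7R)-4-(3-methylbut-2-en-1-yl)-4-[(2R)-5-methyl-2-(prop-1-en-2-yl)hex-5-en-1-yl]-3,5-dioxo-7-propylnonanedioate F1. Dieckmann condensation of F1 with LiN(SiMe3)2 gives the trione methyl (3S)-3-[(5R)-2-hydroxy-5-(3-methylbut-2-en-1-yl)-5-[(2R)-5-methyl-2-(prop-1-en-2-yl)hex-5-en-1-yl]-4,6-dioxocyclohex-1-en-1-yl]hexanoate F2, which has a free ring CH2 between two carbonyls. Hydrolysis of 22 (LiOH, aq. THF, 0 °C) gives (2S,3R)-3-[(tert-butyldimethylsilyl)oxy]-2-methylbutanoic acid F3. Coupling of F2 with F3 by DCC and DMAP (O-acylation, then DMAP-promoted O-to-C acyl shift, the standard route to 2-acyl cyclic 1,3-diones) comes back to the route at 26.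

Step 8. The ion pair may discriminate the enolate faces poorly, because the acyclic enolate can adopt both geometries and the two existing stereocenters are remote; O-prenylation may also compete. The fallback replaces catalyst control by a covalently bound auxiliary. It sets out from 13, which is condensed with tert-butyl valinate (enantiomer chosen to give 15 with the alkylation solvent used; cat. TsOH, 4 Å sieves, benzene, 50 °C) to the chelated enamino ester 1-tert-butyl 7-methyl (2Z,5R)-3-{[1-(tert-butoxy)-3-methyl-1-oxobutan-2-yl]amino}-2-[(2R)-5-methyl-2-(prop-1-en-2-yl)hex-5-en-1-yl]-5-propylhept-2-enedioate F4. Deprotonation with LDA and alkylation of the lithio-enamine with 14 at −78 °C gives the quaternary imine 1-tert-butyl 7-methyl (2S,5R)-3-{[1-(tert-butoxy)-3-methyl-1-oxobutan-2-yl]imino}-2-(3-methylbut-2-en-1-yl)-2-[(2R)-5-methyl-2-(prop-1-en-2-yl)hex-5-en-1-yl]-5-propylheptanedioate F5; the attacked face is chosen through the solvent system (toluene with HMPA, or THF). Mild aqueous acid hydrolysis of F5 comes back to the route at 15.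

Step 16. The hydroxyl may close onto the other flanking ring carbonyl and give the regioisomeric pyranone, the cis-dimethyl relationship may be lost by enolisation or by β-elimination and re-addition, and the prenyl group may cyclise onto an enol oxygen if the acid is too strong. The fallback closes the pyranone while the second flanking carbon is still an ester. It sets out from 18 and 24, which are joined as in the first stage of step 14, but 25 is isolated. HF·pyridine in MeCN removes the silyl group of 25 and the δ-hydroxy-1,3-diketone cyclodehydrates onto the only flanking ketone, giving the dihydropyranone methyl (5S,6R)-5,6-dimethyl-4-oxo-5,6-dihydro-4H-pyran-3-carboxylate that carries at C-2 the quaternary carbon with its prenyl group, chain and keto ester arm F6. Dieckmann condensation of F6 with LiN(SiMe3)2 (1.1 equiv, THF, −78 °C) gives the methyl ester of 29 F7. Neutral ester cleavage of F7 with Me3SnOH in 1,2-dichloroethane at 70 °C comes back to the route at 29.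

Further compounds
F1 | step 14 | 1,9-dimethyl (4S,7R)-4-(3-methylbut-2-en-1-yl)-4-[(2R)-5-methyl-2-(prop-1-en-2-yl)hex-5-en-1-yl]-3,5-dioxo-7-propylnonanedioate | COC(=O)CC(=O)[C@@](CC=C(C)C)(C[C@@H](CCC(C)=C)C(C)=C)C(=O)C[C@@H](CCC)CC(=O)OC
F2 | step 14 | methyl (3S)-3-[(5R)-2-hydroxy-5-(3-methylbut-2-en-1-yl)-5-[(2R)-5-methyl-2-(prop-1-en-2-yl)hex-5-en-1-yl]-4,6-dioxocyclohex-1-en-1-yl]hexanoate | C=C(C)CC[C@H](C[C@@]1(CC=C(C)C)C(=O)C([C@@H](CCC)CC(=O)OC)=C(O)CC1=O)C(=C)C
F3 | step 14 | (2S,3R)-3-[(tert-butyldimethylsilyl)oxy]-2-methylbutanoic acid | C[C@@H](O[Si](C)(C)C(C)(C)C)[C@H](C)C(=O)O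
F4 | step 8 | 1-tert-butyl 7-methyl (2Z,5R)-3-{[1-(tert-butoxy)-3-methyl-1-oxobutan-2-yl]amino}-2-[(2R)-5-methyl-2-(prop-1-en-2-yl)hex-5-en-1-yl]-5-propylhept-2-enedioate (the structures of F4 and F5 do not show the hand of the valinate) | CC(C)(C)OC(=O)/C(C[C@@H](CCC(C)=C)C(C)=C)=C(\NC(C(C)C)C(=O)OC(C)(C)C)C[C@@H](CCC)CC(=O)OC
F5 | step 8 | 1-tert-butyl 7-methyl (2S,5R)-3-{[1-(tert-butoxy)-3-methyl-1-oxobutan-2-yl]imino}-2-(3-methylbut-2-en-1-yl)-2-[(2R)-5-methyl-2-(prop-1-en-2-yl)hex-5-en-1-yl]-5-propylheptanedioate | CC(C)(C)OC(=O)[C@@](CC=C(C)C)(C[C@@H](CCC(C)=C)C(C)=C)C(=NC(C(C)C)C(=O)OC(C)(C)C)C[C@@H](CCC)CC(=O)OC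
F6 | step 16 | methyl (5S,6R)-5,6-dimethyl-4-oxo-5,6-dihydro-4H-pyran-3-carboxylate carrying at C-2 the quaternary carbon with prenyl group, (2R)-5-methyl-2-(prop-1-en-2-yl)hex-5-en-1-yl chain and (4R)-6-methoxy-1,6-dioxo-4-propylhexan-1-yl arm | COC(=O)C1=C(O[C@H](C)[C@H](C)C1=O)[C@@](CC=C(C)C)(C[C@@H](CCC(C)=C)C(C)=C)C(=O)C[C@@H](CCC)CC(=O)OC
F7 | step 16 | methyl (3S)-3-[(2R,3S,8R)-5-hydroxy-2,3-dimethyl-8-(3-methylbut-2-en-1-yl)-8-[(2R)-5-methyl-2-(prop-1-en-2-yl)hex-5-en-1-yl]-4,7-dioxo-3,4,7,8-tetrahydro-2H-chromen-6-yl]hexanoate | C=C(C)CC[C@H](C[C@@]1(CC=C(C)C)C(=O)C([C@@H](CCC)CC(=O)OC)=C(O)C2=C1O[C@H](C)[C@H](C)C2=O)C(=C)C
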